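# Synthesis proposal for target 20, the (E)-caffeate of a tricyclic methylene alcohol

## Conventions and assumptions

- **Locants.** The core is numbered as a norbornane: C1 (bridgehead CH), C2 (carbinol carbon), C3, C4 (quaternary bridgehead), C5, C6 (methylene-bearing), C7 (methyl-bearing bridge). Ring A is C4–C8(CMe2)–C9–C10–C11–C7, and C12 is the exocyclic CH2. "Exo" means on the side of the C7 bridge.
- **Assumption on the racemic stage.** Compounds 2 and 4 are achiral; 5 to 9 are racemates, and their names and SMILES show the enantiomer that is carried on. From 10 onwards all compounds are single enantiomers.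
- **Assumption on supply.** β-Homocyclocitral 1 is taken as a purchasable flavour chemical.
- **Compound numbers.** 1 β-homocyclocitral; 2 its dimethyl acetal; 3 trichloroacetyl chloride; 4 dichloroketene; 5 dichlorocyclobutanone; 6 dichlorocyclopentanone; 7 keto acetal; 8 keto aldehyde; 9 endo ketol; 10 camphanate of 9; 11 methylene camphanate; 12 endo methylene alcohol; 13 methylene ketone; 14 exo methylene alcohol; 15 caffeic acid; 16 tris-silyl caffeate; 17 bis-silyl caffeic acid; 18 mixed anhydride; 19 bis-silyl ester; 20 target.

## Analysis of the target

Target 20 is the (E)-caffeate of a tricyclic C15 alcohol: a norbornane (C1–C7) with an exocyclic methylene (C12) on C6, the ester oxygen on C2, and a cyclohexane (ring A, with a gem-dimethyl group on C8 and a methyl on C7) fused across the C4–C7 bond. It has four stereocentres, (1R,2R,4R,7S) with these locants: C1 and C4 are tied to each other by the bicycle, the C7 methyl lies syn to the C2–C3 bridge (so ring A is cis-fused to the cyclopentane C1–C6–C5–C4–C7), and the C2 oxygen is exo, on the same side as that methyl. C8, C4 and C7 are three contiguous fully substituted carbons, and C4 and C7 are adjacent quaternary stereocentres; building this array is the main difficulty, and no chiral-pool terpene maps onto the skeleton. The sensitive parts are the catechol (air oxidation once deprotonated), the cinnamate ester (base and nucleophiles), the 1,1-disubstituted alkene and the norbornyl framework (acid-induced alkene migration and Wagner–Meerwein shifts), and the hindered exo alcohol that must be acylated late. The strategy rests on one observation: C4 and C7 belong both to ring A and to the methylene-bearing cyclopentane, so they correspond to the two carbons of the tetrasubstituted alkene of a cyclogeranyl unit that already carries the C3–C2 side chain on C4. A suprafacial two-carbon cycloaddition across that alkene makes both quaternary centres at once in the only relative configuration the target allows, and C1 can be inserted afterwards by a one-carbon ring expansion. The C1–C2 bond then follows from an aldol closure that is possible only on the face the arm occupies, so only C2 and the absolute configuration need separate control.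

## Retrosynthetic reasoning

**Ester bond C2–O–acyl (20 ⇒ 19 ⇒ 14 + 17).** The caffeoyl group is attached last, because the catechol and the cinnamate are the most fragile parts and the coupling is convergent. The catechol is carried as the bis-silyl ether (19, from acid 17, made from caffeic acid 15), which is removed by buffered fluoride; this spares the ester, the alkene and the acid-sensitive skeleton. The forward reaction has to acylate a hindered exo alcohol without touching C2.

**C2–H bond (14 ⇒ 13 ⇒ 12).** The exo configuration at C2 is traced to hydride addition to ketone 13. The C7 methyl screens the exo face and C6 is sp2, so the endo face is open and the exo alcohol should result. Ketone 13 comes from oxidation of the endo alcohol 12, so the C2 configuration delivered by the earlier ring closure does not have to be the right one.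

**C6=C12 bond and the absolute configuration (12 ⇒ 11 ⇒ 10 ⇒ 9).** The methylene is traced to a C6 ketone, because that ketone is what makes the next disconnection possible. The β-hydroxy ketone must be masked during the olefination, and the mask is chosen to do a second job: camphanate 10 is one of two separable diastereomers obtained from racemic ketol 9. Resolution and protection therefore cost one operation, and the auxiliary leaves by methanolysis of 11.

**C1–C2 bond (9 ⇒ 8 ⇒ 7).** Cutting C1–C2 as an aldol bond opens the norbornane to a cis-fused bicyclic ketone with an acetaldehyde arm on C4 (8, stored as acetal 7). The cut is made here because the alternative enolisation towards C5 could only close a cyclobutane, so the regiochemistry is built in. The arm can reach C1 only from its own face, which fixes C1 relative to C4 and C7.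

**Removal of C1 (7 ⇒ 6 ⇒ 5).** The cyclopentanone is contracted by one carbon: C1 is taken out between C6 and C7, leaving cyclobutanone 5. The two chlorines on C5 make the forward ring expansion regioselective and are then removed reductively.

**C4–C5 and C7–C6 bonds (5 ⇒ 2 + 4; 4 ⇐ 3; 2 ⇐ 1).** Both ring-fusion quaternary centres are cut in one [2+2] disconnection, giving the tetrasubstituted alkene 2 and dichloroketene 4, which is generated from trichloroacetyl chloride 3. Acetal 2 is one step from the commercial aldehyde 1. The cut is placed here because a suprafacial addition can only give the cis relationship of arm and methyl that the target needs.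

## Alternatives that were turned down

**Alternative 1: semipinacol ring expansion of an epoxy cyclobutanol.**
- *Disconnection and key step.* The C1–C7 bond is traced to a 1,2-shift. In the epoxy alcohol A2, C7 is still bonded to C6, C6 is a bridgehead carbinol of a bicyclo[3.1.1]heptane, and C1–C2 carry an epoxide anti to C7. A Lewis acid opens the epoxide at C1, the antiperiplanar C6–C7 bond migrates to C1, and C6 becomes a ketone. The product is the endo ketol A1, the same compound as 9.
- *For.* The shift is stereospecific, driven by release of cyclobutane strain, and gives a single C2 epimer. The C7 methyl sits over the three-carbon bridge of A2, which should direct epoxidation to the required face. On these points it is stronger than the reversible aldol used here.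
- *Against.* A2 already contains the C4/C7 quaternary pair in a cyclobutane, which would itself have to come from a ketene cycloaddition to the same hindered alkene. A further carbocyclisation and an epoxidation are then needed to arrive at the ketol 9 that the chosen route reaches in five steps. Epoxide opening at C2, hydride shift and migration of C5 are competing paths.
- *Comparison.* The endgame is identical (methylenation, inversion at C2, acylation). The chosen route gives up the stereospecific C2 in exchange for a much shorter path to the same ketol.

**Alternative 2: hydrogen-atom-transfer radical cyclisation closing ring A.**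
- *Disconnection and key step.* The C4–C8 bond is cut. Iron-catalysed hydrogen-atom transfer from a silane to the isopropenyl terminus of cyclopentenone A4 gives the tertiary C8 radical, which adds 6-exo to the enone β-carbon C4. The product is the cis-fused keto ester A3, the tert-butyl ester analogue of 7.
- *For.* A radical is well suited to the most congested bond, between two fully substituted carbons. A4 has a single stereocentre (C7) that could be set by asymmetric catalysis, so no resolution would be needed; on absolute stereocontrol this alternative is stronger.
- *Against.* A4 is a 3,4,4-trisubstituted cyclopentenone that needs several steps. Its β,β-disubstituted enone next to quaternary C7 is a poor radical acceptor, so simple reduction of the alkene competes. The ester arm of A3 needs redox adjustment, with the ketone protected, before the aldol.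
- *Comparison.* The chosen route sets C4 and C7 together in the second step from a commercial C11 aldehyde, with the arm already at the aldehyde oxidation level, at the price of a late-stage halving of material.

**Alternative 3: allylsilane conjugate cyclisation onto a bicyclic enone.**
- *Disconnection and key step.* The C4–C5 bond is cut. Lewis-acid activation of enone A6, which carries a 2-(trimethylsilylmethyl)vinyl group on C1, lets the terminal alkene carbon attack C4; silicon is lost and the C6=C12 methylene appears. The product is the methylene ketone A5, identical with 13.
- *For.* The endgame is the shortest of all: the methylene and the C2 ketone are in place, so no aldol, no olefination and no protecting group at C2 are needed. In step economy after the key step it is clearly stronger.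
- *Against.* A6 requires the bicyclic enone with quaternary C7 and a branched substituent on C1 next to it, in the one configuration that can reach C4; that centre is epimerisable. The cyclisation must create quaternary C4 between C8 and C7 through a bridging transition state, and protodesilylation competes. It is also racemic unless C7 is set asymmetrically.
- *Comparison.* The chosen route places its one uncertain step early, on cheap material and in an intermolecular reaction with an early, asynchronous transition state, and then continues with conventional steps.

Key step: step 2

## Route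

Step 1
Reactants: 1 β-homocyclocitral [(2,6,6-trimethylcyclohex-1-en-1-yl)acetaldehyde]
Product: 2 2-(2,2-dimethoxyethyl)-1,3,3-trimethylcyclohex-1-ene
Conditions: HC(OMe)3, MeOH, PPTS (cat.), rt
Reagents that add atoms: trimethyl orthoformate, COC(OC)OC; methanol, CO
Why: Acid-catalysed acetalisation with the orthoformate as water scavenger; the mild pyridinium acid should leave the tetrasubstituted β,γ-alkene where it is, and no stereocentre is formed.

Step 2
Reactants: 2 2-(2,2-dimethoxyethyl)-1,3,3-trimethylcyclohex-1-ene; 3 trichloroacetyl chloride
Product: 5 cis-8,8-dichloro-1-(2,2-dimethoxyethyl)-2,2,6-trimethylbicyclo[4.2.0]octan-7-one (racemic; acetal arm and methyl on the same face), via dichloroketene 4 (not isolated)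
Conditions: Zn(Cu), Et2O–DME (4:1), slow addition of 3, sonication, 15–25 °C
Reagents that add atoms: none
Why: Zinc removes two chlorines from 3 by reductive 1,2-elimination and so produces dichloroketene 4 at a low stationary concentration. The electron-poor ketene adds to the electron-rich tetrasubstituted alkene through the concerted, asynchronous [π2s+π2a] path, in which the alkene first engages the central ketene carbon and the CCl2 terminus closes afterwards. The closest known reaction type is the dichloroketene–alkene cycloaddition under zinc/trichloroacetyl chloride conditions, which is used on tri- and tetrasubstituted cycloalkenes as the first stage of a cyclopentanone annulation. The four-membered ring is closed by cycloaddition (the σ bonds C4–C5 and C7–C6 form in one step, not by an exo or endo ring closure), and it can only be cis-fused to ring A because the addition is suprafacial on a cyclohexene. C4 and C7 are both set by this suprafacial delivery, which places the acetal arm and the methyl on the same face; the two faces of 2 are enantiotopic, so 5 is a racemate. The carbonyl carbon is expected to bond to the less encumbered C7 and the CCl2 carbon to C4, but this need not be controlled, since the other orientation gives the same ketone 7 after steps 3 and 4. What the step needs is for cycloaddition to outrun ketene oligomerisation and Lewis-acid attack on the acetal; this is served by the nucleophilic tetrasubstituted alkene, slow addition of excess 3, and DME to bind the ZnCl2 formed.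

Step 3
Reactants: 5 cis-8,8-dichloro-1-(2,2-dimethoxyethyl)-2,2,6-trimethylbicyclo[4.2.0]octan-7-one
Product: 6 cis-3,3-dichloro-3a-(2,2-dimethoxyethyl)-4,4,7a-trimethyloctahydro-2H-inden-2-one (racemic)
Conditions: CH2N2, Et2O–MeOH, 0 °C to rt
Reagents that add atoms: diazomethane, C=[N+]=[N-]
Why: Diazomethane ring expansion of an α,α-dichlorocyclobutanone: addition to the strained, electron-poor carbonyl is followed by a 1,2-shift with loss of N2, and the chlorine-bearing carbon does not migrate, so C7 migrates with retention and the new CH2 (C1) enters between C6 and C7. The dichlorocyclopentanone formed is far less reactive, so homologation should stop after one carbon.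

Step 4
Reactants: 6 cis-3,3-dichloro-3a-(2,2-dimethoxyethyl)-4,4,7a-trimethyloctahydro-2H-inden-2-one
Product: 7 cis-3a-(2,2-dimethoxyethyl)-4,4,7a-trimethyloctahydro-2H-inden-2-one (racemic)
Conditions: Zn dust, NH4Cl, MeOH, rt
Reagents that add atoms: none
Why: Reductive dechlorination of an α,α-dichloro ketone through zinc enolates, twice; the buffered methanolic medium keeps the dimethyl acetal intact and no stereocentre is touched.

Step 5
Reactants: 7 cis-3a-(2,2-dimethoxyethyl)-4,4,7a-trimethyloctahydro-2H-inden-2-one
Product: 9 2-endo-hydroxy C6 ketone of the tricyclic skeleton [11-hydroxy-2,2,6-trimethyltricyclo[5.2.2.0(1,6)]undecan-8-one; racemic; C1, C4 and C7 as in the target], via keto aldehyde 8 (not isolated)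
Conditions: 2 M aq. HCl, THF, rt to 40 °C
Reagents that add atoms: water, O
Why: Acetal hydrolysis releases 8, and an acid-catalysed intramolecular aldol addition (5-(enolexo)-exo-trig) closes C1–C2; only the C1 enol can reach the aldehyde, since the C5 enol would have to form a cyclobutane, and C1 is fixed by bridging on the face of the arm. The C2 hydroxyl is expected endo (hydrogen-bonded closure towards the C6 enol oxygen, and an exo hydroxyl would sit under the syn C7 methyl); any exo epimer is removed by chromatography. Dehydration towards the bridgehead is excluded by Bredt's rule.

Step 6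
Reactants: 9 2-endo-hydroxy C6 ketone (racemic)
Product: 10 (1S,4R)-camphanate of the 2-endo-hydroxy C6 ketone, single diastereomer with C1, C4 and C7 as in the target
Conditions: (1S)-(−)-camphanic chloride, pyridine, DMAP (cat.), CH2Cl2, 0 °C to rt; separation of the two diastereomers by chromatography and crystallisation
Reagents that add atoms: (1S,4R)-camphanic chloride, O=C(Cl)[C@@]12CC[C@@](C)(C(=O)O1)C2(C)C
Why: DMAP-catalysed acylation turns the enantiomers of 9 into diastereomeric esters that differ in polarity and lattice energy (classical resolution); the configuration is to be assigned by X-ray diffraction, with the camphanoyl group as internal reference. The ester also masks the β-hydroxy ketone against retro-aldol cleavage in the next step.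

Step 7
Reactants: 10 (1S,4R)-camphanate of the 2-endo-hydroxy C6 ketone
Product: 11 (1S,4R)-camphanate of the 2-endo-hydroxy 6-methylene compound [(1R,6S,7R,8S)-2,2,6-trimethyl-11-methylidenetricyclo[5.2.2.0(1,6)]undecan-8-yl camphanate]
Conditions: Zn, CH2Br2, TiCl4, THF (reagent pre-formed and aged at 5 °C); then 10, CH2Cl2, 0 °C to rt
Reagents that add atoms: dibromomethane, BrCBr
Why: Takai–Lombardo methylenation: the non-basic gem-dimetallic methylene reagent converts hindered, enolisable ketones into methylene compounds and leaves esters and lactones alone, so the camphanate survives and no retro-aldol or epimerisation can occur.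

Step 8
Reactants: 11 (1S,4R)-camphanate of the 2-endo-hydroxy 6-methylene compound
Product: 12 (1R,6S,7R,8S)-2,2,6-trimethyl-11-methylidenetricyclo[5.2.2.0(1,6)]undecan-8-ol (2-endo alcohol)
Conditions: K2CO3 (cat.), MeOH, 50 °C
Reagents that add atoms: none
Why: Base-catalysed transesterification with the solvent; with the ketone gone there is no retro-aldol path, and the isolated alkene is inert to methoxide.

Step 9
Reactants: 12 2-endo methylene alcohol
Product: 13 (1R,6S,7R)-2,2,6-trimethyl-11-methylidenetricyclo[5.2.2.0(1,6)]undecan-8-one (C2 ketone)
Conditions: Dess–Martin periodinane, CH2Cl2, 0 °C to rt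
Reagents that add atoms: none
Why: Dess–Martin oxidation under near-neutral conditions; the β,γ-unsaturated ketone cannot move into conjugation because the carbon between the two sp2 centres is the bridgehead C1.

Step 10
Reactants: 13 C2 ketone
Product: 14 (1R,6S,7R,8R)-2,2,6-trimethyl-11-methylidenetricyclo[5.2.2.0(1,6)]undecan-8-ol (2-exo alcohol)
Conditions: LiAlH4, THF, −78 to 0 °C
Reagents that add atoms: none
Why: Hydride addition to a norbornanone whose exo face is screened by the syn C7 methyl, as in the reduction of camphor to isoborneol; the endo face is open because C6 is sp2, so hydride enters endo and the hydroxyl ends exo, which sets C2.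

Step 11
Reactants: 15 caffeic acid
Product: 17 (E)-3-[3,4-bis(tert-butyldimethylsilyloxy)phenyl]prop-2-enoic acid, via tris-silyl derivative 16 (not isolated)
Conditions: TBSCl, imidazole, DMF, rt; then AcOH–THF–H2O, rt
Reagents that add atoms: tert-butyldimethylsilyl chloride, CC(C)(C)[Si](C)(C)Cl
Why: Exhaustive silylation followed by selective hydrolysis of the labile silyl ester; the aryl silyl ethers survive dilute acetic acid and the E alkene is untouched.

Step 12
Reactants: 14 2-exo alcohol; 17 (E)-3-[3,4-bis(tert-butyldimethylsilyloxy)phenyl]prop-2-enoic acid
Product: 19 bis-silyl ether of the target [2-exo-yl (E)-3-[3,4-bis(tert-butyldimethylsilyloxy)phenyl]prop-2-enoate], via mixed anhydride 18 (not isolated)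
Conditions: 2,4,6-trichlorobenzoyl chloride, Et3N, THF, rt; then 14, DMAP, toluene, rt to 60 °C
Reagents that add atoms: none
Why: Yamaguchi esterification: the mixed anhydride is opened regioselectively by DMAP and the acylpyridinium acylates hindered secondary alcohols; bonding is at oxygen, so C2 keeps its configuration and the E alkene is retained.

Step 13
Reactants: 19 bis-silyl ether of the target
Product: 20 target, (1R,6S,7R,8R)-2,2,6-trimethyl-11-methylidenetricyclo[5.2.2.0(1,6)]undecan-8-yl (2E)-3-(3,4-dihydroxyphenyl)prop-2-enoate
Conditions: TBAF, AcOH, THF, 0 °C, under argon
Reagents that add atoms: none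
Why: Fluoride cleavage of aryl silyl ethers; the acetic acid buffer keeps the catechol protonated, which avoids air oxidation of the catecholate and attack on the cinnamate ester.

## Compound list

1 | β-homocyclocitral, (2,6,6-trimethylcyclohex-1-en-1-yl)acetaldehyde | CC1=C(CC=O)C(C)(C)CCC1 | starting material
2 | 2-(2,2-dimethoxyethyl)-1,3,3-trimethylcyclohex-1-ene | COC(OC)CC1=C(C)CCCC1(C)C | intermediate
3 | trichloroacetyl chloride | ClC(Cl)(Cl)C(Cl)=O | starting material
4 | dichloroketene | O=C=C(Cl)Cl | intermediate
5 | cis-8,8-dichloro-1-(2,2-dimethoxyethyl)-2,2,6-trimethylbicyclo[4.2.0]octan-7-one (racemic, enantiomer shown) | COC(OC)C[C@@]12C(Cl)(Cl)C(=O)[C@]1(C)CCCC2(C)C | intermediate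
6 | cis-3,3-dichloro-3a-(2,2-dimethoxyethyl)-4,4,7a-trimethyloctahydro-2H-inden-2-one (racemic, enantiomer shown) | COC(OC)C[C@@]12C(Cl)(Cl)C(=O)C[C@]1(C)CCCC2(C)C | intermediate
7 | cis-3a-(2,2-dimethoxyethyl)-4,4,7a-trimethyloctahydro-2H-inden-2-one (racemic, enantiomer shown) | COC(OC)C[C@@]12CC(=O)C[C@]1(C)CCCC2(C)C | intermediate
8 | cis-(4,4,7a-trimethyl-2-oxooctahydro-1H-inden-3a-yl)acetaldehyde (racemic, enantiomer shown) | O=CC[C@@]12CC(=O)C[C@]1(C)CCCC2(C)C | intermediate
9 | 2-endo-hydroxy C6 ketone, 11-hydroxy-2,2,6-trimethyltricyclo[5.2.2.0(1,6)]undecan-8-one (racemic, enantiomer shown) | O=C1C[C@]23C[C@H](O)[C@H]1[C@]2(C)CCCC3(C)C | intermediate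
10 | (1S,4R)-camphanate of 9, diastereomer with C1, C4, C7 as in the target | O=C1C[C@]23C[C@H](OC(=O)[C@@]45CC[C@@](C)(C(=O)O4)C5(C)C)[C@H]1[C@]2(C)CCCC3(C)C | intermediate
11 | (1S,4R)-camphanate of the 2-endo-hydroxy 6-methylene compound | C=C1C[C@]23C[C@H](OC(=O)[C@@]45CC[C@@](C)(C(=O)O4)C5(C)C)[C@H]1[C@]2(C)CCCC3(C)C | intermediate
12 | (1R,6S,7R,8S)-2,2,6-trimethyl-11-methylidenetricyclo[5.2.2.0(1,6)]undecan-8-ol (2-endo alcohol) | C=C1C[C@]23C[C@H](O)[C@H]1[C@]2(C)CCCC3(C)C | intermediate
13 | (1R,6S,7R)-2,2,6-trimethyl-11-methylidenetricyclo[5.2.2.0(1,6)]undecan-8-one | C=C1C[C@]23CC(=O)[C@H]1[C@]2(C)CCCC3(C)C | intermediate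
14 | (1R,6S,7R,8R)-2,2,6-trimethyl-11-methylidenetricyclo[5.2.2.0(1,6)]undecan-8-ol (2-exo alcohol) | C=C1C[C@]23C[C@@H](O)[C@H]1[C@]2(C)CCCC3(C)C | intermediate
15 | caffeic acid | O=C(O)/C=C/c1ccc(O)c(O)c1 | starting material
16 | tert-butyldimethylsilyl (E)-3-[3,4-bis(tert-butyldimethylsilyloxy)phenyl]prop-2-enoate | CC(C)(C)[Si](C)(C)OC(=O)/C=C/c1ccc(O[Si](C)(C)C(C)(C)C)c(O[Si](C)(C)C(C)(C)C)c1 | intermediate
17 | (E)-3-[3,4-bis(tert-butyldimethylsilyloxy)phenyl]prop-2-enoic acid | O=C(O)/C=C/c1ccc(O[Si](C)(C)C(C)(C)C)c(O[Si](C)(C)C(C)(C)C)c1 | intermediate
18 | mixed anhydride of 17 with 2,4,6-trichlorobenzoic acid | O=C(/C=C/c1ccc(O[Si](C)(C)C(C)(C)C)c(O[Si](C)(C)C(C)(C)C)c1)OC(=O)c1c(Cl)cc(Cl)cc1Cl | intermediate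
19 | bis(tert-butyldimethylsilyl) ether of the target | C=C1C[C@]23C[C@@H](OC(=O)/C=C/c4ccc(O[Si](C)(C)C(C)(C)C)c(O[Si](C)(C)C(C)(C)C)c4)[C@H]1[C@]2(C)CCCC3(C)C | intermediate
20 | (1R,6S,7R,8R)-2,2,6-trimethyl-11-methylidenetricyclo[5.2.2.0(1,6)]undecan-8-yl (2E)-3-(3,4-dihydroxyphenyl)prop-2-enoate | C=C1C[C@]23C[C@@H](OC(=O)/C=C/c4ccc(O)c(O)c4)[C@H]1[C@]2(C)CCCC3(C)C | target

## Step count and least certain steps

Total steps: 13. Longest linear sequence: 12 (steps 1 to 10, 12 and 13); step 11 prepares the side chain.

**Step 2 (key step).**
- *Most likely failure.* Ketene oligomerisation outruns a slow cycloaddition, because the alkene is tetrasubstituted and C4 sits next to the quaternary C8. The second failure path is cleavage of the acetal by ZnCl2 and the acid chloride.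
- *Fallback, from 1 back to 8: an intramolecular ketene cycloaddition.* Aldehyde 1 is reduced (NaBH4, MeOH) to homocyclogeraniol F1. O-Alkylation with bromoacetic acid (NaH, THF) gives the alkoxyacetic acid F2, and oxalyl chloride gives the acid chloride F3. Triethylamine in refluxing toluene converts F3 into the alkoxyketene F4, which adds across C4=C7 within the molecule to give the oxa-bridged cyclobutanone F5. Intramolecular ketene additions tolerate tetrasubstituted alkenes much better than bimolecular ones, and no acetal is present. Diazomethane expansion, in which the oxygen-bearing carbon does not migrate, gives the α-alkoxy cyclopentanone F6. SmI2 in THF–MeOH cleaves the C5–O bond to the keto alcohol F7, and Dess–Martin oxidation gives keto aldehyde 8, which closes to 9 under the conditions of step 5.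

**Step 5.**
- *Most likely failure.* Incomplete or reversible closure (retro-aldol opening of the strained ketol), intermolecular condensation of 8 on prolonged acid treatment, and formation of both C2 epimers.
- *Fallback, from 7 back to 9: an irreversible closure onto an oxocarbenium ion.* Acid-catalysed exchange of 7 with benzyl alcohol (p-TsOH, toluene, removal of MeOH) gives the dibenzyl acetal F8. TMSOTf and i-Pr2NEt in CH2Cl2 form the enol silane in the flask and bring about a Mukaiyama-type addition to the acetal, giving the benzyl ether F9; the C5 enol silane cannot cyclise and returns to ketone on work-up. Hydrogenolysis (H2, Pd/C, EtOAc) gives 9 under neutral conditions.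

**Step 6.**
- *Most likely failure.* The two camphanates fail to separate (co-elution or co-crystallisation), or partial retro-aldol cleavage occurs during acylation.
- *Fallback, from 9 back to 10.* The enantiomers of 9 are separated by preparative chromatography on a chiral stationary phase, and the correct enantiomer is then acylated with camphanic chloride, which in that case serves only as the protecting group. No new compound arises.

**Step 7.**
- *Most likely failure.* No addition to a carbonyl that is shielded on both faces (C11H2 on the exo side, the acyloxy oxygen on the endo side), or Lewis-acid damage to the ester during a long reaction.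
- *Fallback, from 9 back to 11: addition of a small nucleophile, then elimination.* Racemic 9 is silylated (TBSOTf, 2,6-lutidine) to the silyl ether F10. Me3SiCH2Li with CeCl3 in THF at −78 °C adds to the ketone to give the β-hydroxysilane F11; either C6 epimer serves. Aqueous HF in MeCN brings about Peterson elimination and removes the silyl ether in the same operation, giving 12 as the racemate. Camphanoylation of racemic 12 and separation of the diastereomers gives 11.

**Step 12.**
- *Most likely failure.* Slow acylation of the exo alcohol under the syn C7 methyl, so that the mixed anhydride is used up by symmetric-anhydride formation or by conjugate addition of DMAP.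
- *Fallback, from 14 to 20: building the cinnamate on the alcohol.* Heating 14 with Meldrum's acid in toluene at 100 °C gives the malonic half ester F12 through a small, reactive acylating species. Knoevenagel–Doebner condensation with 3,4-dihydroxybenzaldehyde (pyridine, piperidine cat., 70 °C) then gives 20 directly with the E geometry and without protecting groups.

## Further compounds

F1 | step 2 | homocyclogeraniol, 2-(2,6,6-trimethylcyclohex-1-en-1-yl)ethanol | CC1=C(CCO)C(C)(C)CCC1
F2 | step 2 | [2-(2,6,6-trimethylcyclohex-1-en-1-yl)ethoxy]acetic acid | CC1=C(CCOCC(=O)O)C(C)(C)CCC1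
F3 | step 2 | [2-(2,6,6-trimethylcyclohex-1-en-1-yl)ethoxy]acetyl chloride | CC1=C(CCOCC(=O)Cl)C(C)(C)CCC1
F4 | step 2 | [2-(2,6,6-trimethylcyclohex-1-en-1-yl)ethoxy]ketene | CC1=C(CCOC=C=O)C(C)(C)CCC1
F5 | step 2 | oxa-bridged tricyclic cyclobutanone (tetrahydrofuran C4–C3–C2–O–C5 cis-fused to the cyclobutanone C4–C5–C6–C7; racemic, enantiomer shown) | O=C1[C@@H]2OCC[C@@]23C(C)(C)CCC[C@@]13C
F6 | step 2 | ring-expanded α-alkoxy cyclopentanone (C1 inserted between C6 and C7; racemic, enantiomer shown) | O=C1C[C@]2(C)CCCC(C)(C)[C@@]23CCO[C@@H]13
F7 | step 2 | cis-3a-(2-hydroxyethyl)-4,4,7a-trimethyloctahydro-2H-inden-2-one (racemic, enantiomer shown) | OCC[C@@]12CC(=O)C[C@]1(C)CCCC2(C)C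
F8 | step 5 | cis-3a-[2,2-bis(benzyloxy)ethyl]-4,4,7a-trimethyloctahydro-2H-inden-2-one (racemic, enantiomer shown) | c1ccccc1COC(OCc1ccccc1)C[C@@]12CC(=O)C[C@]1(C)CCCC2(C)C
F9 | step 5 | 2-benzyloxy C6 ketone of the tricyclic skeleton (racemic; endo epimer shown) | O=C1C[C@]23C[C@H](OCc4ccccc4)[C@H]1[C@]2(C)CCCC3(C)C
F0 | step 6 | none | none
F10 | step 7 | tert-butyldimethylsilyl ether of ketol 9 (racemic, enantiomer shown) | O=C1C[C@]23C[C@H](O[Si](C)(C)C(C)(C)C)[C@H]1[C@]2(C)CCCC3(C)C
F11 | step 7 | 6-hydroxy-6-(trimethylsilylmethyl) adduct of F10 (racemic; epimer from endo-face attack shown) | C[Si](C)(C)C[C@]1(O)C[C@]23C[C@H](O[Si](C)(C)C(C)(C)C)[C@H]1[C@]2(C)CCCC3(C)C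
F12 | step 12 | malonic acid mono ester of alcohol 14 | C=C1C[C@]23C[C@@H](OC(=O)CC(=O)O)[C@H]1[C@]2(C)CCCC3(C)C
A1 | alternative 1 | 2-endo-hydroxy C6 ketone of the tricyclic skeleton (same compound as 9) | O=C1C[C@]23C[C@H](O)[C@H]1[C@]2(C)CCCC3(C)C
A2 | alternative 1 | epoxy cyclobutanol: bicyclo[3.1.1]heptane with bridgehead carbinol C6, C1–C2 epoxide anti to C7, ring A on C4–C7 | O[C@]12C[C@@]3(C[C@@H]4O[C@@H]41)C(C)(C)CCC[C@]32C
A3 | alternative 2 | tert-butyl (cis-4,4,7a-trimethyl-2-oxooctahydroinden-3a-yl)acetate | CC(C)(C)OC(=O)C[C@@]12CC(=O)C[C@]1(C)CCCC2(C)C
A4 | alternative 2 | tert-butyl 2-[5-methyl-5-(4-methylpent-4-en-1-yl)-3-oxocyclopent-1-en-1-yl]acetate | C=C(C)CCC[C@@]1(C)CC(=O)C=C1CC(=O)OC(C)(C)C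
A5 | alternative 3 | tricyclic methylene C2 ketone (same compound as 13) | C=C1C[C@]23CC(=O)[C@H]1[C@]2(C)CCCC3(C)C
A6 | alternative 3 | 4,4,7a-trimethyl-1-[3-(trimethylsilyl)prop-1-en-2-yl]-1,4,5,6,7,7a-hexahydro-2H-inden-2-one | C=C(C[Si](C)(C)C)[C@H]1C(=O)C=C2C(C)(C)CCC[C@]21C
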